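Start with the rate.

| flask | starting material | second substrate | free catalyst | temperature | remark | time |
|---|---|---|---|---|---|---|
| gamma | 0.24 M | 0.24 M | 1 mM | 35 °C | run made earlier |  |
| alpha | 0.36 M | 0.24 M | 1 mM | 35 °C | run made earlier |  |
| Monday's | 0.24 M (fed, over 12 d) | 0.240 M | 1.0 mM |  | the addition at 5 °C, then warmed to 35 °C; the feed brings no volume worth counting | 20 d |
| Friday's | 0.24 M (fed, over 12 d) | 0.240 M | 1.0 mM | 35 °C | all else is in the flask from the start; the feed brings no volume worth counting | 20 d |
| Saturday's | 0.24 M | 0.240 M (in portions, 5, over 12 d) | 1.0 mM | 35 °C | first portion at the start, last at 12 d | 20 d |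
| Thursday's | 0.24 M | 0.240 M | 1.0 mM | 35 °C | everything together at the start | 20 d |

| run | time / d | target / % |
|---|---|---|
| gamma | 2.50 | 27 |
| gamma | 8.00 | 60 |
| gamma | 12.0 | 64 |
| gamma | 20.0 | 72 |
| alpha | 0.500 | 5 |
| alpha | 1.04 | 10 |
| alpha | 2.50 | 19 |
| alpha | 6.00 | 44 |

(each reading ± 2 percentage points)

- the flask with the highest amount of target, in percent of the starting material charged ("all alike" if they lie within 1.5 percentage points) (Monday's / Friday's / Saturday's / Thursday's / all alike)
- final target, as a percentage of the starting material charged, in Monday's
- final target, as a percentage of the starting material charged, in Friday's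
- final target, as a percentage of the starting material charged, in Saturday's
- final target, as a percentage of the starting material charged, in Thursday's

- what was read earlier has a scatter of 2 percentage points, one standard deviation
- steps thought possible: starting material + free catalyst <-> catalyst intermediate A; catalyst intermediate A -> free catalyst + target; second substrate + free catalyst <-> catalyst intermediate B; catalyst intermediate B -> free catalyst + second product; second substrate + free catalyst -> spent catalyst A; free catalyst -> spent catalyst B
- the earlier runs do not show what temperature does; that part of a forecast is a guess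

By 2.50 d the gamma run has averaged 0.0259 M d⁻¹ of target, and the alpha run 0.0274 M d⁻¹, with 1.50 times the [starting material]. As a reading, then, the rate is close to zero order in [starting material], and I take it to follow the live catalyst. Friday's feed brings 0.0200 M d⁻¹. I call gamma's early rate divided by the feed rate the headroom, here 1.30: above one, gamma's early pace is faster than the feed.

Now turn the question round. A Friday's target that keeps pace with the feed reaches gamma's 72% at 8.64 d. But between 2.50 d and 8.00 d the gamma run reads 0.0144 M d⁻¹ on average, which is 0.720 of that feed, so less than the feed, and by those readings 0.0960 M of starting material is still unconverted at 8.00 d. So the headroom, as read on gamma, falls below one inside that window. My reckoning for Friday's is therefore the 20.8% of the charge fed by 2.50 d, plus a modest tail. Thursday's repeats gamma's recipe.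

The forecast picks Saturday's at 80%, with Thursday's 71%, Monday's 52% and Friday's 14% (range 7% to 28%): “Friday's slow feed leaves the catalyst mostly free, so it dies within days”. Its Friday's figure is lower than my base figure.

The flasks give Saturday's the lead at 86.7%, then Thursday's 71.0%, Monday's 59.7% and Friday's 27.7%.

    starting material + free catalyst ⇌ catalyst intermediate A (K = 51.0 M⁻¹, k = 38.0 M⁻¹ h⁻¹, Ea = 60.0 kJ mol⁻¹, ΔH = −60.0 kJ mol⁻¹)
    catalyst intermediate A → free catalyst + target (k = 2.10 h⁻¹, Ea = 99.0 kJ mol⁻¹)
    second substrate + free catalyst ⇌ catalyst intermediate B (K = 3.00 M⁻¹, k = 36.0 M⁻¹ h⁻¹, Ea = 76.0 kJ mol⁻¹, ΔH = −61.0 kJ mol⁻¹)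
    catalyst intermediate B → free catalyst + second product (k = 4.20 h⁻¹, Ea = 88.0 kJ mol⁻¹)
    second substrate + free catalyst → spent catalyst A (k = 0.0860 M⁻¹ h⁻¹, Ea = 91.0 kJ mol⁻¹)
    free catalyst → spent catalyst B (k = 0.00510 h⁻¹, Ea = 112 kJ mol⁻¹)
    (constants at 35 °C)

Friday's ends at 27.7%, above my 20.8%, with 72% of its starting material still there, so a headroom of 1.30 did not carry the feed through. At 1.89 d in Friday's, second substrate takes up free catalyst 6.3 times as fast as starting material does, forward steps alone. The neighbour flask is Friday's with 0.0040 M of free catalyst. With rate in proportion to catalyst, its headroom is 5.18, and gamma's window scales to 2.88 of the feed, above one, so target should keep pace past 8.00 d. Computed, it ends at 94.1%.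

The readings are calculated with made-up constants; scatter was added.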